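The route rests on making the C5–C10 bond last. This bond is common to rings A and B, C10 is quaternary (a tertiary cation once C1=C10 is protonated) and C5 is α to the C6 oxygen (an enol carbon of a C6 ketone). In one operation the key step should therefore turn a ten-membered ring into the trans-decalin, close rings A and B together and set C10 and C5, leaving a 7-en-6-one that carries the handles for the 6α- and 8α-oxygens. Its precursor is a (2Z,5E)-cyclodeca-2,5-dienone with the (13R)-silyloxy side chain on C9, reached by an alkynyl anionic oxy-Cope ring expansion.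

Key step: step 8

Remarks on the chemistry (assumptions)
- Ring carbons carry labdane numbers from compound 8 on. In 8, C6 is the carbonyl carbon, C1 the alkenylated α-carbon and C4 the gem-dimethyl carbon; C10 and C9 are the alkenyl carbons; C7 and C8 come from propyne.
- The target is read as (13R)-6α-angeloyloxylabd-14-ene-8α,13-diol with 5α-H, 9α-H, 10β-CH3 and 8β-CH3. Commercial (R)-linalool of high enantiomeric purity supplies C13.
- C1 of ketone 8 is configurationally labile and too remote from C13 for substrate control, so it is set by the catalyst in step 5. The sense of induction cannot be predicted, so the ligand antipode that gives 2R is the one used.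
- The Z geometry fixed in step 3 and the 2R centre of 8 together determine C9 in step 7.

Step 1
Reactants: 1 (R)-linalool
Product: 2 (R)-linalool tert-butyldimethylsilyl ether
Conditions: TBSOTf, 2,6-lutidine, CH2Cl2, 0 °C to rt
Reagents that add atoms: tert-butyldimethylsilyl trifluoromethanesulfonate, CC(C)(C)[Si](C)(C)OS(=O)(=O)C(F)(F)F
Why: Silylation of a hindered tertiary alcohol with a silyl triflate and a hindered pyridine base is routine and does not touch the C13 stereocentre.

Step 2
Reactants: 2 (R)-linalool tert-butyldimethylsilyl ether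
Product: 3 (4R)-4-(tert-butyldimethylsilyloxy)-4-methylhex-5-enal
Conditions: O3, CH2Cl2/MeOH, NaHCO3, −78 °C, Sudan red 7B end-point; then Me2S, −78 °C to rt
Reagents that add atoms: ozone, [O-][O+]=O
Why: Ozonolysis is much faster at the electron-rich trisubstituted alkene than at the vinyl group next to the silyloxy-bearing quaternary carbon, so titration to the indicator end-point and reductive work-up should cleave only the isopropylidene unit.

Step 3
Reactants: 3 (4R)-4-(tert-butyldimethylsilyloxy)-4-methylhex-5-enal
Product: 4 (3R,6Z)-3-(tert-butyldimethylsilyloxy)-7-iodo-3-methylocta-1,6-diene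
Conditions: [Ph3PEt]I, n-BuLi, THF, 0 °C; I2, −78 °C; NaHMDS, −20 °C; then 3, −78 to −20 °C
Reagents that add atoms: ethyltriphenylphosphonium iodide, CC[P+](c1ccccc1)(c1ccccc1)c1ccccc1.[I-]; iodine, II
Why: Wittig olefination with the α-iodoethylidene ylide (Stork–Zhao-type) is known to give (Z)-2-iodoalk-2-enes, with iodine cis to the chain, which is the geometry the later rearrangement needs.

Step 4
Reactants: 5 3,3-dimethylcyclohexanone
Product: 6 (5,5-dimethylcyclohex-1-enyloxy)trimethylsilane
Conditions: LDA, THF, −78 °C; TMSCl, −78 °C to rt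
Reagents that add atoms: chlorotrimethylsilane, C[Si](C)(C)Cl
Why: Kinetic deprotonation of 3,3-dimethylcyclohexanone occurs at C6, away from the neopentyl C2 position, and O-silylation fixes this regiochemistry as the silyl enol ether.

Step 5
Reactants: 6 (5,5-dimethylcyclohex-1-enyloxy)trimethylsilane; 4 (3R,6Z)-3-(tert-butyldimethylsilyloxy)-7-iodo-3-methylocta-1,6-diene
Product: 8 (2R)-2-[(2Z,6R)-6-(tert-butyldimethylsilyloxy)-6-methylocta-2,7-dien-2-yl]-5,5-dimethylcyclohexanone, via tributyltin enolate 7 (not isolated)
Conditions: Bu3SnF, Pd(OAc)2 (5 mol %), (R)-DIFLUORPHOS (6 mol %), toluene, 60 °C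
Reagents that add atoms: none
Why: Palladium-catalysed α-alkenylation of a ketone through its tin enolate (enolate cross-coupling with retention of the Z-iodide geometry) runs without strong base and should therefore neither epimerise nor conjugate the β,γ-unsaturated product; the new centre C1 (C2 of the cyclohexanone) is set by the chiral bisphosphine on palladium, independently of the remote C13.

Step 6
Reactants: 8 (2R)-2-[(2Z,6R)-6-(tert-butyldimethylsilyloxy)-6-methylocta-2,7-dien-2-yl]-5,5-dimethylcyclohexanone; 9 propyne
Product: 12 (1R,2R)-2-[(2Z,6R)-6-(tert-butyldimethylsilyloxy)-6-methylocta-2,7-dien-2-yl]-5,5-dimethyl-1-(prop-1-ynyl)cyclohexanol, via prop-1-ynyllithium 10 (not isolated), via dichloro(prop-1-ynyl)cerium 11 (not isolated)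
Conditions: 9, n-BuLi, THF, −78 °C; CeCl3, −78 °C; then 8, −78 °C; aqueous work-up
Reagents that add atoms: none
Why: 1,2-Addition of a weakly basic organocerium acetylide avoids enolisation of the labile ketone; the axial methyl at C4 blocks axial attack, so the alkyne should enter equatorially, trans to the equatorial alkenyl group, which sets C6 as the (1R,2R) carbinol with axial OH.

Step 7
Reactants: 12 (1R,2R)-2-[(2Z,6R)-6-(tert-butyldimethylsilyloxy)-6-methylocta-2,7-dien-2-yl]-5,5-dimethyl-1-(prop-1-ynyl)cyclohexanol
Product: 15 (2Z,4R,5E)-4-[(3R)-3-(tert-butyldimethylsilyloxy)-3-methylpent-4-enyl]-3,5,9,9-tetramethylcyclodeca-2,5-dienone, via potassium alkoxide 13 (not isolated), via potassium allenolate 14 (not isolated)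
Conditions: KH, 18-crown-6, THF, 0 °C to rt; inverse quench into cold aq NH4Cl
Reagents that add atoms: none
Why: Anionic oxy-Cope ring expansion of a 1-alkynyl-2-alkenylcyclohexanol: the trans-diequatorial alkoxide should rearrange through a chair-like transition state that breaks C1–C6 and forms C8–C9, which gives the (E)-C1=C10 alkene and transfers the C1 configuration to C9 (9R, the Z-placed C11 being pseudo-axial), and protonation of the allenolate at C7 from the ring exterior gives the (2Z)-enone.

Step 8
Reactants: 15 (2Z,4R,5E)-4-[(3R)-3-(tert-butyldimethylsilyloxy)-3-methylpent-4-enyl]-3,5,9,9-tetramethylcyclodeca-2,5-dienone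
Product: 17 (13R)-13-(tert-butyldimethylsilyloxy)labda-7,14-dien-6-one, via C5=C6 dienol 16 (not isolated)
Conditions: TsOH (anhydrous, 0.2 equiv), CH2Cl2, 0 °C to rt
Reagents that add atoms: none
Why: Proposed new method: the acid should convert the enone reversibly into its cross-conjugated C5=C6 dienol 16 and protonate the strained (E)-C1=C10 alkene at C1, after which the tertiary C10 cation is captured across the ring by the enol carbon C5 and the protonated enone loses H+ to give 17. The closest known chemistry is the acid-promoted transannular cyclisation of germacrane-type (E)-cyclodeca-1(10)-enes to eudesmane decalins, here with an enol in place of an alkene as the π-nucleophile. Both rings close through the single transannular C5–C10 bond, ring A (C1–C2–C3–C4–C5–C10) in a 6-(enolexo)-endo-trig mode and ring B (C5–C6–C7–C8–C9–C10) in a 6-(enolendo)-exo-trig mode. C10 is controlled by C9: in the chair–chair-like conformer that keeps the C9 side chain pseudo-equatorial, C5 reaches the C10 face on the side of C8, which places the C20 methyl anti to H9 (10β); C5, being α to the ketone, is settled thermodynamically by acid-mediated enolisation as the trans fusion (5α-H). The step needs protonation of C1=C10 in preference to the enone and the C14=C15 vinyl group, and C-alkylation at C5 in preference to proton loss from C9 or C20; the strain and trisubstitution of the E-cyclodecene alkene and the proximity of C5 to C10 across the ring are expected to secure this, while the sub-stoichiometric acid in a non-nucleophilic solvent should leave the tertiary allylic silyl ether intact.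

Step 9
Reactants: 17 (13R)-13-(tert-butyldimethylsilyloxy)labda-7,14-dien-6-one
Product: 18 (13R)-13-(tert-butyldimethylsilyloxy)-7α,8α-epoxylabd-14-en-6-one
Conditions: 30% aq H2O2, NaOH (cat.), MeOH, 0 °C to rt
Reagents that add atoms: hydrogen peroxide, OO
Why: Weitz–Scheffer nucleophilic epoxidation of a β,β-disubstituted cyclohexenone (as with isophorone): hydroperoxide should add to C8 on the α face, anti to the axial C10 methyl and the C9 side chain, so ring closure gives the 7α,8α-epoxide and fixes the C8–O bond as α.

Step 10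
Reactants: 18 (13R)-13-(tert-butyldimethylsilyloxy)-7α,8α-epoxylabd-14-en-6-one
Product: 19 (13R)-13-(tert-butyldimethylsilyloxy)-8α-hydroxylabd-14-en-6-one
Conditions: SmI2 (2.2 equiv), THF/MeOH, −90 °C
Reagents that add atoms: none
Why: SmI2 reduces α,β-epoxy ketones through the ketyl with selective cleavage of the Cα–O bond (C7–O), which leaves the tertiary C8–O bond and its configuration untouched and gives the β-hydroxy ketone.

Step 11
Reactants: 19 (13R)-13-(tert-butyldimethylsilyloxy)-8α-hydroxylabd-14-en-6-one
Product: 20 (13R)-13-(tert-butyldimethylsilyloxy)labd-14-ene-6α,8α-diol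
Conditions: Li, NH3(l)/THF, MeOH, −78 °C; then NH4Cl
Reagents that add atoms: none
Why: Dissolving-metal reduction of a hindered cyclohexanone gives the thermodynamically preferred equatorial alcohol, here 6α-OH, whereas hydride reagents would attack from the α face and give the axial 6β-alcohol; the isolated alkene and the silyl ether are inert at −78 °C.

Step 12
Reactants: 20 (13R)-13-(tert-butyldimethylsilyloxy)labd-14-ene-6α,8α-diol; 21 angelic acid
Product: 23 (13R)-6α-angeloyloxy-13-(tert-butyldimethylsilyloxy)labd-14-en-8α-ol, via angelic 2,4,6-trichlorobenzoic anhydride 22 (not isolated)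
Conditions: 21, 2,4,6-Cl3C6H2COCl, Et3N, toluene, rt; then 20, 80 °C
Reagents that add atoms: none
Why: Yamaguchi-type acylation through the mixed anhydride without a nucleophilic amine catalyst is a stereoconservative way to make angelates (no Z to E isomerisation to the tiglate), and only the secondary equatorial 6α-hydroxyl should react, the tertiary 8α-hydroxyl being too hindered.

Step 13
Reactants: 23 (13R)-6α-angeloyloxy-13-(tert-butyldimethylsilyloxy)labd-14-en-8α-ol
Product: 24 (13R)-6α-angeloyloxylabd-14-ene-8α,13-diol (target)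
Conditions: TBAF, AcOH, THF, rt to 45 °C
Reagents that add atoms: none
Why: Fluoride cleavage of the tertiary silyl ether under acetic acid buffering should avoid both base-induced isomerisation of the angelate and acid ionisation of the tertiary allylic alcohol.

Compound list
1 | (R)-linalool, (3R)-3,7-dimethylocta-1,6-dien-3-ol | C=C[C@](C)(O)CCC=C(C)C | starting material
2 | (R)-linalool tert-butyldimethylsilyl ether | C=C[C@](C)(O[Si](C)(C)C(C)(C)C)CCC=C(C)C | intermediate
3 | (4R)-4-(tert-butyldimethylsilyloxy)-4-methylhex-5-enal | C=C[C@](C)(O[Si](C)(C)C(C)(C)C)CCC=O | intermediate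
4 | (3R,6Z)-3-(tert-butyldimethylsilyloxy)-7-iodo-3-methylocta-1,6-diene | C=C[C@](C)(O[Si](C)(C)C(C)(C)C)CC/C=C(/C)I | intermediate
5 | 3,3-dimethylcyclohexanone | CC1(C)CCCC(=O)C1 | starting material
6 | (5,5-dimethylcyclohex-1-enyloxy)trimethylsilane | C[Si](C)(C)OC1=CCCC(C)(C)C1 | intermediate
7 | tributyl(5,5-dimethylcyclohex-1-enyloxy)stannane | CCCC[Sn](CCCC)(CCCC)OC1=CCCC(C)(C)C1 | intermediate (not isolated)
8 | (2R)-2-[(2Z,6R)-6-(tert-butyldimethylsilyloxy)-6-methylocta-2,7-dien-2-yl]-5,5-dimethylcyclohexanone | O=C1CC(C)(C)CC[C@@H]1/C(C)=C\CC[C@@](C)(O[Si](C)(C)C(C)(C)C)C=C | intermediate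
9 | propyne | CC#C | starting material
10 | prop-1-ynyllithium | [Li]C#CC | intermediate (not isolated)
11 | dichloro(prop-1-ynyl)cerium | CC#C[Ce](Cl)Cl | intermediate (not isolated)
12 | (1R,2R)-2-[(2Z,6R)-6-(tert-butyldimethylsilyloxy)-6-methylocta-2,7-dien-2-yl]-5,5-dimethyl-1-(prop-1-ynyl)cyclohexanol | CC#C[C@@]1(O)CC(C)(C)CC[C@@H]1/C(C)=C\CC[C@@](C)(O[Si](C)(C)C(C)(C)C)C=C | intermediate
13 | potassium alkoxide of 12 | CC#C[C@@]1([O-])CC(C)(C)CC[C@@H]1/C(C)=C\CC[C@@](C)(O[Si](C)(C)C(C)(C)C)C=C.[K+] | intermediate (not isolated)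
14 | potassium (5E)-cyclodeca-1,2,5-trien-1-olate (allenolate, allene axis not assigned) | [K+].[O-]C1=C=C(C)[C@H](CC[C@@](C)(O[Si](C)(C)C(C)(C)C)C=C)/C(C)=C/CCC(C)(C)C1 | intermediate (not isolated)
15 | (2Z,4R,5E)-4-[(3R)-3-(tert-butyldimethylsilyloxy)-3-methylpent-4-enyl]-3,5,9,9-tetramethylcyclodeca-2,5-dienone | O=C1/C=C(C)\[C@H](CC[C@@](C)(O[Si](C)(C)C(C)(C)C)C=C)/C(C)=C/CCC(C)(C)C1 | intermediate (precursor of the key step)
16 | C5=C6 dienol tautomer of 15 (enol geometry not fixed) | OC1/C=C(C)\[C@H](CC[C@@](C)(O[Si](C)(C)C(C)(C)C)C=C)/C(C)=C/CCC(C)(C)C=1 | intermediate (not isolated)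
17 | (13R)-13-(tert-butyldimethylsilyloxy)labda-7,14-dien-6-one (5α-H, 9α-H, 10β-CH3) | C=C[C@](C)(O[Si](C)(C)C(C)(C)C)CC[C@@H]1[C@@]2(C)CCCC(C)(C)[C@@H]2C(=O)C=C1C | intermediate (product of the key step)
18 | (13R)-13-(tert-butyldimethylsilyloxy)-7α,8α-epoxylabd-14-en-6-one | C=C[C@](C)(O[Si](C)(C)C(C)(C)C)CC[C@@H]1[C@@]2(C)CCCC(C)(C)[C@@H]2C(=O)[C@H]3O[C@@]13C | intermediate
19 | (13R)-13-(tert-butyldimethylsilyloxy)-8α-hydroxylabd-14-en-6-one | C=C[C@](C)(O[Si](C)(C)C(C)(C)C)CC[C@@H]1[C@@]2(C)CCCC(C)(C)[C@@H]2C(=O)C[C@@]1(C)O | intermediate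
20 | (13R)-13-(tert-butyldimethylsilyloxy)labd-14-ene-6α,8α-diol | C=C[C@](C)(O[Si](C)(C)C(C)(C)C)CC[C@@H]1[C@@]2(C)CCCC(C)(C)[C@@H]2[C@@H](O)C[C@@]1(C)O | intermediate
21 | angelic acid, (Z)-2-methylbut-2-enoic acid | C/C=C(/C)C(=O)O | starting material
22 | (Z)-2-methylbut-2-enoic 2,4,6-trichlorobenzoic anhydride | C/C=C(/C)C(=O)OC(=O)c1c(Cl)cc(Cl)cc1Cl | intermediate (not isolated)
23 | (13R)-6α-angeloyloxy-13-(tert-butyldimethylsilyloxy)labd-14-en-8α-ol | C=C[C@](C)(O[Si](C)(C)C(C)(C)C)CC[C@@H]1[C@@]2(C)CCCC(C)(C)[C@@H]2[C@@H](OC(=O)/C(C)=C\C)C[C@@]1(C)O | intermediate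
24 | (13R)-6α-angeloyloxylabd-14-ene-8α,13-diol | C=C[C@](C)(O)CC[C@@H]1[C@@]2(C)CCCC(C)(C)[C@@H]2[C@@H](OC(=O)/C(C)=C\C)C[C@@]1(C)O | target

Total step count: 13. Longest linear sequence: 12 steps (steps 1–3 and 5–13, from (R)-linalool).

Steps most likely to fail

1. Step 8. What may go wrong: proton loss from the C10 cation toward C9 (which conjugates the diene and erases the only ring stereocentre) or toward C20, capture of the cation by the carbonyl oxygen, enolisation toward C9 instead of C5, attack on the wrong face of C10, or acid ionisation at the tertiary allylic silyl ether. The fallback sets out from 15 and comes back at 17, and it replaces the proton by an epoxide as initiator and the enol by a preformed enol silane. mCPBA (NaHCO3, CH2Cl2, 0 °C) should epoxidise only the strained, electron-rich C1=C10 alkene from the ring exterior to give the 1,10-epoxide F1. LDA and TMSCl (THF, −78 °C) then remove the α′ proton at C5 kinetically to give the trimethylsilyl dienol ether F2. MeAlCl2 (CH2Cl2, −78 °C) should open the epoxide at the tertiary C10 with anti attack of the enol silane carbon C5, to give the 1β-hydroxy enone F3; this combines an epoxide-initiated cyclisation terminated by a silyl enol ether with the transannular course of 1(10)-epoxygermacrane to eudesmanol closures. The C1 hydroxyl is removed by Barton–McCombie deoxygenation through the imidazolylthiocarbonate F4 (1,1′-thiocarbonyldiimidazole, DMAP, CH2Cl2; then Bu3SnH, AIBN, toluene, 80 °C), which returns 17.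

2. Step 5. What may go wrong: insufficient facial discrimination at C1 by the catalyst, or epimerisation of the β,γ-unsaturated ketone during coupling or isolation, either of which would carry both ring series forward as inseparable remote diastereomers. The fallback sets out from 6 and 4 and comes back at 8, and it replaces catalyst control in the C–C coupling by a catalyst-controlled reduction that turns the two C2 epimers into separable diastereomers. The same tin-enolate coupling with an achiral phosphine (P(t-Bu)3) gives 8 together with its C2 epimer F5. Reduction of the mixture with (S)-Me-CBS and catecholborane (toluene, −78 °C, which spares the alkenes) should deliver hydride to the same carbonyl face of both epimers, so the 2R ketone gives the cis alcohol F6 and the 2S ketone the trans alcohol F7. The two are separated by chromatography, and Dess–Martin oxidation of F6 (NaHCO3, CH2Cl2, 0 °C) returns configurationally defined 8; F7 can be oxidised, epimerised and recycled.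

3. Step 7. What may go wrong: retro-addition of the hindered tertiary propargylic alkoxide (loss of propynide) in competition with the [3,3] shift, protonation of the allenolate to the 2E enone, or base-induced double-bond migration through C9 before the quench. The fallback sets out from 8 and comes back at 15, and it uses an alkene instead of the alkyne as the second π-component. (Z)-Prop-1-enyllithium (from (Z)-1-bromopropene and t-BuLi) with CeCl3 should add equatorially to 8 to give the dialkenyl carbinol F8. KH and 18-crown-6 (THF, rt) then effect the classical anionic oxy-Cope ring expansion of a trans-1,2-dialkenylcyclohexanol to the potassium enolate F9, which is trapped with TMSCl as the regiodefined silyl enol ether F10. Saegusa–Ito oxidation (Pd(OAc)2, MeCN, rt) introduces the C7=C8 double bond and returns 15; a 2E isomer, if formed, should relax to 2Z on brief treatment with catalytic PhSSPh under light.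

Further compounds
F1 | step 8 | 1,10-epoxide of 15 (labdane numbering, oxygen on the ring-exterior face) | O=C1/C=C(C)\[C@H](CC[C@@](C)(O[Si](C)(C)C(C)(C)C)C=C)[C@@]2(C)O[C@@H]2CCC(C)(C)C1
F2 | step 8 | trimethylsilyl C5=C6 dienol ether of F1 (enol geometry not fixed) | C[Si](C)(C)OC1/C=C(C)\[C@H](CC[C@@](C)(O[Si](C)(C)C(C)(C)C)C=C)[C@@]2(C)O[C@@H]2CCC(C)(C)C=1
F3 | step 8 | (13R)-13-(tert-butyldimethylsilyloxy)-1β-hydroxylabda-7,14-dien-6-one | C=C[C@](C)(O[Si](C)(C)C(C)(C)C)CC[C@@H]1[C@@]2(C)[C@H](O)CCC(C)(C)[C@@H]2C(=O)C=C1C
F4 | step 8 | O-1β imidazole-1-carbothioate of F3 | C=C[C@](C)(O[Si](C)(C)C(C)(C)C)CC[C@@H]1[C@@]2(C)[C@H](OC(=S)n3ccnc3)CCC(C)(C)[C@@H]2C(=O)C=C1C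
F5 | step 5 | (2S)-epimer of 8 | O=C1CC(C)(C)CC[C@H]1/C(C)=C\CC[C@@](C)(O[Si](C)(C)C(C)(C)C)C=C
F6 | step 5 | (1R,2R)-cis-2-[(2Z,6R)-6-(tert-butyldimethylsilyloxy)-6-methylocta-2,7-dien-2-yl]-5,5-dimethylcyclohexanol | O[C@@H]1CC(C)(C)CC[C@@H]1/C(C)=C\CC[C@@](C)(O[Si](C)(C)C(C)(C)C)C=C
F7 | step 5 | (1R,2S)-trans-2-[(2Z,6R)-6-(tert-butyldimethylsilyloxy)-6-methylocta-2,7-dien-2-yl]-5,5-dimethylcyclohexanol | O[C@@H]1CC(C)(C)CC[C@H]1/C(C)=C\CC[C@@](C)(O[Si](C)(C)C(C)(C)C)C=C
F8 | step 7 | (1S,2R)-2-[(2Z,6R)-6-(tert-butyldimethylsilyloxy)-6-methylocta-2,7-dien-2-yl]-5,5-dimethyl-1-[(Z)-prop-1-enyl]cyclohexanol | C/C=C\[C@@]1(O)CC(C)(C)CC[C@@H]1/C(C)=C\CC[C@@](C)(O[Si](C)(C)C(C)(C)C)C=C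
F9 | step 7 | potassium (1Z,5E)-cyclodeca-1,5-dien-1-olate from F8 (8S, 9 as in 15, labdane numbering) | [K+].[O-]/C1=C\[C@@H](C)[C@H](CC[C@@](C)(O[Si](C)(C)C(C)(C)C)C=C)/C(C)=C/CCC(C)(C)C1
F10 | step 7 | trimethylsilyl enol ether of F9 | C[Si](C)(C)O/C1=C\[C@@H](C)[C@H](CC[C@@](C)(O[Si](C)(C)C(C)(C)C)C=C)/C(C)=C/CCC(C)(C)C1
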